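**Plan**

- Retrosynthesis: the two benzyl ethers and the ring B C–acetyl bond are cut first. Three ring B bonds are then cut together: carbonyl carbon to the acetyl-bearing CH, the adjacent C–O carbon to the bridge-bearing carbon, and the same carbonyl carbon to C(CH3)2. This leads back to a 2-benzyl-3-ethoxy-4,4-dimethylcyclobutenone and ethoxyacetylene.
- The cyclobutenone is cut at its C2–CH2 bond (Negishi coupling of a ring A benzylzinc with a 2-bromocyclobutenone), and the four-membered ring is cut into dimethylketene and ethoxyacetylene ([2+2]).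
- Forward: ring A is bought as 2,6-dihydroxy-4-methoxyacetophenone and turned into a benzylic chloride (steps 1–4). The cyclobutenone is built and brominated (steps 5–6) and the fragments are joined (step 7). Ring B, the only ring made, is closed in step 8, then hydrolysed, C-acetylated and debenzylated (steps 9–11).
- Enabling feature: ring B is a 2-acetyl-4,4-dimethylcyclohexane-1,3,5-trione. Its quaternary C4 (two methyl groups) lies between the oxygen-bearing carbons C3 and C5, so a dienylketene closing onto this carbon cannot aromatise and stops as a dienone that already carries the 1,3,5-oxygen pattern.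
- Stereochemistry: the target has no stereocentre and no stereogenic double bond, so nothing has to be set; the one transient stereocentre of the cascade is racemic and is lost within the same step.

Key step: step 8

Remark: the enolised triones of ring B are drawn as one tautomer each; the tautomers interconvert, and the drawing of the final compound is the one in the target SMILES.

**Step 1**
Reactants: 1 2,6-dihydroxy-4-methoxyacetophenone
Product: 3 3-acetyl-2,4-dihydroxy-6-methoxybenzaldehyde, via α-chloro ether 2 (not isolated)
Conditions: Cl2CHOMe (1.2 equiv), TiCl4 (3 equiv), CH2Cl2, -10 to 0 °C; then ice-cold 1 M aqueous HCl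
Reagents that add atoms: dichloromethyl methyl ether (COC(Cl)Cl); water (O)
Why: Rieche formylation, in which the titanium-bound phenoxide attacks the oxocarbenium ion from Cl2CHOMe at the only type of free ring position (C3 and C5 are equivalent) and aqueous work-up hydrolyses the α-chloro ether to the aldehyde, while the chelated acetyl group stays untouched.

**Step 2**
Reactants: 3 3-acetyl-2,4-dihydroxy-6-methoxybenzaldehyde
Product: 4 3-acetyl-2,4-bis(benzyloxy)-6-methoxybenzaldehyde
Conditions: BnBr (2.5 equiv), K2CO3, DMF, 60 °C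
Reagents that add atoms: benzyl bromide (BrCc1ccccc1)
Why: Williamson ether synthesis on two phenols made acidic by their ortho carbonyl groups, where O-alkylation should prevail over C-alkylation on this acyl-deactivated ring.

**Step 3**
Reactants: 4 3-acetyl-2,4-bis(benzyloxy)-6-methoxybenzaldehyde
Product: 5 1-[2,6-bis(benzyloxy)-3-(hydroxymethyl)-4-methoxyphenyl]ethan-1-one
Conditions: NaBH4 (0.5 equiv), THF/MeOH, -20 to 0 °C
Reagents that add atoms: none
Why: Chemoselective borohydride reduction, since the aldehyde is far more electrophilic than the aryl methyl ketone flanked by two benzyloxy groups and should be the only carbonyl reduced at low temperature.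

**Step 4**
Reactants: 5 1-[2,6-bis(benzyloxy)-3-(hydroxymethyl)-4-methoxyphenyl]ethan-1-one
Product: 7 1-[2,6-bis(benzyloxy)-3-(chloromethyl)-4-methoxyphenyl]ethan-1-one, via benzylic mesylate 6 (not isolated)
Conditions: MsCl, 2,4,6-collidine, LiCl, DMF, 0 °C; cold aqueous work-up, crude chloride used at once
Reagents that add atoms: lithium chloride ([Li+].[Cl-])
Why: Mesylation followed by in situ SN2 displacement with chloride is the standard mild way to turn acid-sensitive, electron-rich benzylic alcohols into chlorides, and the hindered collidine should not quaternise the product.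

**Step 5**
Reactants: 8 ethoxyacetylene; 9 isobutyryl chloride
Product: 11 3-ethoxy-4,4-dimethylcyclobut-2-en-1-one, via dimethylketene 10 (not isolated)
Conditions: Et3N, Et2O, 0 °C to reflux (8 as its commercial solution in hexanes)
Reagents that add atoms: none
Why: Dehydrohalogenation of the acid chloride gives dimethylketene, which is trapped as it forms in the known regioselective ketene–ynol ether [2+2] cycloaddition (alkyne CH carbon to the ketene carbonyl carbon) to give the 3-alkoxycyclobutenone.

**Step 6**
Reactants: 11 3-ethoxy-4,4-dimethylcyclobut-2-en-1-one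
Product: 12 2-bromo-3-ethoxy-4,4-dimethylcyclobut-2-en-1-one
Conditions: NBS, CH2Cl2, 0 to 25 °C
Reagents that add atoms: N-bromosuccinimide (O=C1CCC(=O)N1Br)
Why: Electrophilic α-bromination of a vinylogous ester, in which C2 is the only nucleophilic carbon because C4 is quaternary and loss of the C2 proton restores the push-pull alkene.

**Step 7**
Reactants: 7 1-[2,6-bis(benzyloxy)-3-(chloromethyl)-4-methoxyphenyl]ethan-1-one; 12 2-bromo-3-ethoxy-4,4-dimethylcyclobut-2-en-1-one
Product: 14 2-{[3-acetyl-2,4-bis(benzyloxy)-6-methoxyphenyl]methyl}-3-ethoxy-4,4-dimethylcyclobut-2-en-1-one, via benzylzinc chloride 13 (not isolated)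
Conditions: Zn dust, LiCl, THF, 25 °C; then 12, Pd(OAc)2 (2 mol %), SPhos (4 mol %), THF, 25 to 50 °C
Reagents that add atoms: none
Why: Negishi coupling, in which LiCl-assisted zinc insertion into the benzylic chloride tolerates the aryl ketone and the benzylzinc chloride transmetalates to the vinylpalladium bromide formed by oxidative addition of zerovalent palladium into the α-bromo enone, so that reductive elimination forges the C2–CH2 bond.

**Step 8**
Reactants: 14 2-{[3-acetyl-2,4-bis(benzyloxy)-6-methoxyphenyl]methyl}-3-ethoxy-4,4-dimethylcyclobut-2-en-1-one; 8 ethoxyacetylene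
Product: 18 4-{[3-acetyl-2,4-bis(benzyloxy)-6-methoxyphenyl]methyl}-3,5-diethoxy-6,6-dimethylcyclohexa-2,4-dien-1-one, via vinylketene 15 (not isolated), via vinylcyclobutenone 16 (not isolated), via dienylketene 17 (not isolated)
Conditions: 8 (5 equiv, added in portions), toluene, sealed tube, 110 °C
Reagents that add atoms: none
Why: Heating opens 14 by conrotatory 4π electrocyclic ring opening to vinylketene 15, whose ketene C=C adds ethoxyacetylene in a [2+2] cycloaddition (the nucleophilic CH carbon of the ynol ether to the ketene carbonyl carbon, the C(OEt) carbon to the bridge-bearing carbon) to give vinylcyclobutenone 16. A second 4π opening gives dienylketene 17, and ring B is closed by a thermally allowed disrotatory 6π electrocyclisation that joins the ketene carbon to the C(CH3)2 terminus. The closest known reaction is the Danheiser annulation of cyclobutenones with alkoxyacetylenes in its variant with 4,4-disubstituted cyclobutenones, which stops at the 2,4-cyclohexadienone, and 3-silyloxycyclobutenones are known to enter the same cascade with silyloxyacetylenes to give resorcinol derivatives. No stereocentre is created in 18, and the racemic quaternary centre of 16 is destroyed when 16 opens. The step needs regioselectivity in the [2+2], secured by the polarisation of the ynol ether and of the ketene, and it needs the ketenes to survive until they are trapped, secured by the benzyl caps on both phenols and by an excess of the alkyne that should outrun a 1,5-hydrogen shift from the inward methyl group. Aromatisation is impossible because C6 is quaternary, so the two ethyl enol ethers and the carbonyl of 18 map onto the three oxygens of ring B and the unsubstituted C2–H sits where the acetyl group is needed.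

**Step 9**
Reactants: 18 4-{[3-acetyl-2,4-bis(benzyloxy)-6-methoxyphenyl]methyl}-3,5-diethoxy-6,6-dimethylcyclohexa-2,4-dien-1-one
Product: 19 4-{[3-acetyl-2,4-bis(benzyloxy)-6-methoxyphenyl]methyl}-3,5-dihydroxy-6,6-dimethylcyclohexa-2,4-dien-1-one
Conditions: 2 M aqueous HCl, THF, 50 °C
Reagents that add atoms: water (O)
Why: Acid hydrolysis of vinylogous esters (protonation at the carbonyl oxygen, conjugate addition of water, loss of ethanol, first at C3 and then at C5) should unveil the enolised 1,3,5-trione, while aryl benzyl ethers are inert to dilute aqueous acid.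

**Step 10**
Reactants: 19 4-{[3-acetyl-2,4-bis(benzyloxy)-6-methoxyphenyl]methyl}-3,5-dihydroxy-6,6-dimethylcyclohexa-2,4-dien-1-one
Product: 21 2-acetyl-6-{[3-acetyl-2,4-bis(benzyloxy)-6-methoxyphenyl]methyl}-3,5-dihydroxy-4,4-dimethylcyclohexa-2,5-dien-1-one, via enol acetate 20 (not isolated)
Conditions: AcCl (1.05 equiv), Et3N, CH2Cl2, 0 °C; then DMAP (0.3 equiv), 25 °C; dilute acid work-up
Reagents that add atoms: acetyl chloride (CC(Cl)=O)
Why: O-acetylation of the triethylammonium enolate followed by DMAP-mediated O-to-C acyl migration (Steglich-type rearrangement of an enol ester) should funnel every regioisomeric enol acetate to the one ring carbon that still bears hydrogen, because that C-acyl product is a hydrogen-bonded enolised triketone whereas acylation at the benzyl-bearing carbon is reversible.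

**Step 11**
Reactants: 21 2-acetyl-6-{[3-acetyl-2,4-bis(benzyloxy)-6-methoxyphenyl]methyl}-3,5-dihydroxy-4,4-dimethylcyclohexa-2,5-dien-1-one
Product: 22 2-acetyl-6-[(3-acetyl-2,4-dihydroxy-6-methoxyphenyl)methyl]-3,5-dihydroxy-4,4-dimethylcyclohexa-2,5-dien-1-one (CNP0224819.0)
Conditions: H2 (1 atm), Pd/C, EtOAc, 25 °C
Reagents that add atoms: none
Why: Hydrogenolysis of the two aryl benzyl ethers over Pd/C under mild neutral conditions should leave the hydrogen-bonded aryl ketone, the enolised triketone and the methylene bridge intact.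

**Compound list**

1 | 2,6-dihydroxy-4-methoxyacetophenone | COc1cc(O)c(C(C)=O)c(O)c1 | starting material
2 | 1-{3-[chloro(methoxy)methyl]-2,6-dihydroxy-4-methoxyphenyl}ethan-1-one (racemic, titanium-bound) | COc1cc(O)c(C(C)=O)c(O)c1C(Cl)OC | intermediate
3 | 3-acetyl-2,4-dihydroxy-6-methoxybenzaldehyde | COc1cc(O)c(C(C)=O)c(O)c1C=O | intermediate
4 | 3-acetyl-2,4-bis(benzyloxy)-6-methoxybenzaldehyde | COc1cc(OCc2ccccc2)c(C(C)=O)c(OCc2ccccc2)c1C=O | intermediate
5 | 1-[2,6-bis(benzyloxy)-3-(hydroxymethyl)-4-methoxyphenyl]ethan-1-one | COc1cc(OCc2ccccc2)c(C(C)=O)c(OCc2ccccc2)c1CO | intermediate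
6 | [3-acetyl-2,4-bis(benzyloxy)-6-methoxyphenyl]methyl methanesulfonate | COc1cc(OCc2ccccc2)c(C(C)=O)c(OCc2ccccc2)c1COS(C)(=O)=O | intermediate
7 | 1-[2,6-bis(benzyloxy)-3-(chloromethyl)-4-methoxyphenyl]ethan-1-one | COc1cc(OCc2ccccc2)c(C(C)=O)c(OCc2ccccc2)c1CCl | intermediate
8 | ethoxyacetylene | C#COCC | starting material
9 | isobutyryl chloride | CC(C)C(Cl)=O | starting material
10 | dimethylketene | CC(C)=C=O | intermediate
11 | 3-ethoxy-4,4-dimethylcyclobut-2-en-1-one | CCOC1=CC(=O)C1(C)C | intermediate
12 | 2-bromo-3-ethoxy-4,4-dimethylcyclobut-2-en-1-one | CCOC1=C(Br)C(=O)C1(C)C | intermediate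
13 | {[3-acetyl-2,4-bis(benzyloxy)-6-methoxyphenyl]methyl}zinc chloride | COc1cc(OCc2ccccc2)c(C(C)=O)c(OCc2ccccc2)c1C[Zn]Cl | intermediate
14 | 2-{[3-acetyl-2,4-bis(benzyloxy)-6-methoxyphenyl]methyl}-3-ethoxy-4,4-dimethylcyclobut-2-en-1-one | CCOC1=C(Cc2c(OC)cc(OCc3ccccc3)c(C(C)=O)c2OCc2ccccc2)C(=O)C1(C)C | intermediate
15 | 2-{[3-acetyl-2,4-bis(benzyloxy)-6-methoxyphenyl]methyl}-3-ethoxy-4-methylpenta-1,3-dien-1-one (vinylketene) | CCOC(=C(C)C)C(=C=O)Cc1c(OC)cc(OCc2ccccc2)c(C(C)=O)c1OCc1ccccc1 | intermediate
16 | 4-{[3-acetyl-2,4-bis(benzyloxy)-6-methoxyphenyl]methyl}-3-ethoxy-4-(1-ethoxy-2-methylprop-1-enyl)cyclobut-2-en-1-one (racemic) | CCOC1=CC(=O)C1(Cc2c(OC)cc(OCc3ccccc3)c(C(C)=O)c2OCc2ccccc2)C(OCC)=C(C)C | intermediate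
17 | 4-{[3-acetyl-2,4-bis(benzyloxy)-6-methoxyphenyl]methyl}-3,5-diethoxy-6-methylhepta-1,3,5-trien-1-one (dienylketene, ketenyl and alkoxyvinyl groups cis on the central double bond) | O=C=C/C(OCC)=C(\C(OCC)=C(C)C)Cc1c(OC)cc(OCc2ccccc2)c(C(C)=O)c1OCc1ccccc1 | intermediate
18 | 4-{[3-acetyl-2,4-bis(benzyloxy)-6-methoxyphenyl]methyl}-3,5-diethoxy-6,6-dimethylcyclohexa-2,4-dien-1-one | CCOC1=CC(=O)C(C)(C)C(OCC)=C1Cc1c(OC)cc(OCc2ccccc2)c(C(C)=O)c1OCc1ccccc1 | intermediate
19 | 4-{[3-acetyl-2,4-bis(benzyloxy)-6-methoxyphenyl]methyl}-3,5-dihydroxy-6,6-dimethylcyclohexa-2,4-dien-1-one | OC1=CC(=O)C(C)(C)C(O)=C1Cc1c(OC)cc(OCc2ccccc2)c(C(C)=O)c1OCc1ccccc1 | intermediate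
20 | 6-{[3-acetyl-2,4-bis(benzyloxy)-6-methoxyphenyl]methyl}-5-hydroxy-4,4-dimethyl-3-oxocyclohexa-1,5-dien-1-yl acetate (one of several enol acetate regioisomers) | CC(=O)OC1=CC(=O)C(C)(C)C(O)=C1Cc1c(OC)cc(OCc2ccccc2)c(C(C)=O)c1OCc1ccccc1 | intermediate
21 | 2-acetyl-6-{[3-acetyl-2,4-bis(benzyloxy)-6-methoxyphenyl]methyl}-3,5-dihydroxy-4,4-dimethylcyclohexa-2,5-dien-1-one | COc1cc(OCc2ccccc2)c(C(C)=O)c(OCc2ccccc2)c1CC1=C(O)C(C)(C)C(O)=C(C(C)=O)C1=O | intermediate
22 | 2-acetyl-6-[(3-acetyl-2,4-dihydroxy-6-methoxyphenyl)methyl]-3,5-dihydroxy-4,4-dimethylcyclohexa-2,5-dien-1-one (CNP0224819.0) | COc1cc(O)c(C(C)=O)c(O)c1CC1=C(O)C(C)(C)C(O)=C(C(C)=O)C1=O | target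

**Step count**

Total: 11 steps. Longest linear sequence: 9 steps (steps 1–4 and 7–11); steps 5–6 form the short branch.

**Steps most likely to fail**

Step 8. The alkoxy-stabilised cyclobutenone may open more slowly than ethoxyacetylene is lost by retro-ene fragmentation at the same temperature. The vinylketene may also be drained by a 1,5-hydrogen shift from its inward methyl group before it meets the alkyne. The fallback sets out from alcohol 5 and brings ring B in preformed. Commercial 2,4,6-trihydroxyacetophenone is dimethylated twice at one ring carbon (MeI, NaOMe, MeOH) to give acetylfilicinic acid F1. F1 has a single free ring carbon, which should be alkylated by the benzylic cation released from 5 under acid catalysis (TsOH, CH2Cl2, 25 °C). This Friedel–Crafts-type benzylation of an enolised triketone gives 21 directly, and the route is rejoined at 21, before step 11.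

Step 7. Zinc insertion into the very electron-rich benzylic chloride may be accompanied by Wurtz-type homocoupling or by ionisation and self-alkylation of the chloride. Transmetalation to the crowded vinylpalladium species may also be slow. The fallback sets out from 11 and 5 and uses the benzylic carbon as an electrophile under acid instead of as a nucleophile. Hydrolysis of 11 (1 M aqueous HCl, THF) should give 3-hydroxy-4,4-dimethylcyclobut-2-en-1-one F2, a strongly acidic vinylogous acid. Its C2 should capture the cation formed from 5 (catalytic TsOH, CH2Cl2) to give 2-{[3-acetyl-2,4-bis(benzyloxy)-6-methoxyphenyl]methyl}-3-hydroxy-4,4-dimethylcyclobut-2-en-1-one F3. O-Ethylation of F3 with Et3OBF4 and i-Pr2NEt should give a single regioisomer, because the two carbonyl groups of the dione form of F3 are equivalent. The route is rejoined at 14.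

Step 10. The acetyl group may be spread over several enol oxygens and migrate only in part, or a second acetyl group may be taken up. The fallback sets out from 19 and makes the C–C bond by condensation instead of acyl transfer. N,N-Dimethylacetamide dimethyl acetal (toluene, 60 °C) can condense only at the one ring carbon able to lose two hydrogens, giving 2-{[3-acetyl-2,4-bis(benzyloxy)-6-methoxyphenyl]methyl}-6-[1-(dimethylamino)ethylidene]-3-hydroxy-4,4-dimethylcyclohex-2-ene-1,5-dione F4. Hydrolysis of this vinylogous amide (aqueous NaOH, MeOH, 50 °C, then dilute HCl) should give 21, where the route is rejoined.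

**Further compounds**

F1 | step 8 | acetylfilicinic acid (2-acetyl-3,5-dihydroxy-4,4-dimethylcyclohexa-2,5-dien-1-one) | CC(=O)C1=C(O)C(C)(C)C(O)=CC1=O
F2 | step 7 | 3-hydroxy-4,4-dimethylcyclobut-2-en-1-one | CC1(C)C(O)=CC1=O
F3 | step 7 | 2-{[3-acetyl-2,4-bis(benzyloxy)-6-methoxyphenyl]methyl}-3-hydroxy-4,4-dimethylcyclobut-2-en-1-one | COc1cc(OCc2ccccc2)c(C(C)=O)c(OCc2ccccc2)c1CC1=C(O)C(C)(C)C1=O
F4 | step 10 | 2-{[3-acetyl-2,4-bis(benzyloxy)-6-methoxyphenyl]methyl}-6-[1-(dimethylamino)ethylidene]-3-hydroxy-4,4-dimethylcyclohex-2-ene-1,5-dione | CN(C)C(C)=C1C(=O)C(Cc2c(OC)cc(OCc3ccccc3)c(C(C)=O)c2OCc2ccccc2)=C(O)C(C)(C)C1=O
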